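**Plan**

1. Numbering: ring A is the benzoate ring (C1 CO2Me, C2 aryl ether O, C4 CH3, C5 prenyl, C6 OH); ring B carries the ether oxygen on C1', CH2OH on C2', and OMe on C4' and C6'.
2. Cuts, in retrosynthetic order: O–Si; C5–prenyl (traced back through an aromatic Claisen shift to a 1,1-dimethylallyl ether on the C6 oxygen); both ring B O–CH3 bonds; ring B itself at C1'–C2' and C5'–C6' (with a CO2Me lost from C1'); finally the ring A O–C1' bond as a phenoxide alkylation.
3. Enabling feature: the C4' and C6' oxygens are 1,3 on ring B and the ether carbon C1' can begin as the sp3 carbon of a malonate, so the crowded aryl–O–aryl bond is a simple O-alkylation of ring A made before ring B exists.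
4. Forward: ring A is bought as 1 and dressed (steps 1–3); ynone 11 is made in two steps (4, 5); ring B is folded from malonate 6 and 11 in step 6; methylation, Claisen shift and desilylation finish (steps 7–9).
5. Stereochemistry: the target has no stereocentre and no stereogenic double bond; the transient centres in 10, 13 and 16 are racemic and are erased.

Key step: step 6

Assumption: compounds 1, 2, 5 and 7 are taken as purchasable; 3-chloro-3-methylbut-1-yne is used directly as the source of the five-carbon unit.

**Route**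

Step 1
Reactants: 1 methyl 2,6-dihydroxy-4-methylbenzoate; 2 3-chloro-3-methylbut-1-yne
Product: 3 methyl 2-hydroxy-4-methyl-6-(2-methylbut-3-yn-2-yloxy)benzoate
Conditions: 2 (1.0 equiv), DBU (1.2 equiv), CuCl2·2H2O (1 mol%), MeCN, 0 °C to rt
Reagents that add atoms: none
Why: Copper-catalysed propargylic etherification of a phenol with a tertiary propargylic chloride (Godfrey-type) should give the hindered tertiary ether, and one equivalent of 2 plus the strong hydrogen bond of the remaining phenol to the ester carbonyl should hold the reaction at the mono-ether.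

Step 2
Reactants: 3 methyl 2-hydroxy-4-methyl-6-(2-methylbut-3-yn-2-yloxy)benzoate
Product: 4 methyl 2-hydroxy-4-methyl-6-(2-methylbut-3-en-2-yloxy)benzoate
Conditions: H2 (1 atm), Pd/CaCO3 poisoned with Pb(OAc)2 (Lindlar catalyst), quinoline, EtOAc, rt
Reagents that add atoms: none
Why: Lindlar semi-hydrogenation of a terminal alkyne stops at the alkene and leaves the aryl ester and aryl ethers untouched.

Step 3
Reactants: 4 methyl 2-hydroxy-4-methyl-6-(2-methylbut-3-en-2-yloxy)benzoate; 5 dimethyl bromomalonate
Product: 6 dimethyl 2-[2-(methoxycarbonyl)-5-methyl-3-(2-methylbut-3-en-2-yloxy)phenoxy]malonate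
Conditions: K2CO3 (1.1 equiv), acetone, rt
Reagents that add atoms: none
Why: Williamson O-alkylation (SN2) of the potassium phenoxide by the doubly carbonyl-activated bromide is the standard entry to aryloxymalonates, and room temperature with only a slight excess of base keeps the tertiary allyl ether and the product malonate intact.

Step 4
Reactants: 7 prop-2-yn-1-ol
Product: 8 triisopropyl(prop-2-yn-1-yloxy)silane
Conditions: TIPSCl, imidazole, CH2Cl2, 0 °C to rt
Reagents that add atoms: triisopropylsilyl chloride, CC(C)[Si](Cl)(C(C)C)C(C)C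
Why: Standard silylation of a primary alcohol with a silyl chloride and imidazole.

Step 5
Reactants: 8 triisopropyl(prop-2-yn-1-yloxy)silane
Product: 11 5-(triisopropylsilyloxy)pent-3-yn-2-one, via lithium acetylide 9 (not isolated), via lithium hemiaminal alkoxide 10 (not isolated)
Conditions: n-BuLi, THF, −78 °C; then MeC(O)N(OMe)Me, −78 to 0 °C; aq. NH4Cl
Reagents that add atoms: N-methoxy-N-methylacetamide, CC(=O)N(C)OC
Why: Acylation of a lithium acetylide with a Weinreb amide, whose chelated tetrahedral adduct 10 prevents over-addition, should release the ynone on aqueous quench.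

Step 6
Reactants: 6 dimethyl 2-[2-(methoxycarbonyl)-5-methyl-3-(2-methylbut-3-en-2-yloxy)phenoxy]malonate; 11 5-(triisopropylsilyloxy)pent-3-yn-2-one
Product: 14 methyl 2-[2,4-dihydroxy-6-(triisopropylsilyloxymethyl)phenoxy]-4-methyl-6-(2-methylbut-3-en-2-yloxy)benzoate, via Michael adduct 12 (not isolated), via cyclohexenedione ester 13 (not isolated)
Conditions: 11 (1.3 equiv), NaOMe (0.1 equiv), THF–MeOH, −20 °C to rt; then NaOMe (3 equiv), MeOH, 0 to 40 °C; aq. NH4Cl
Reagents that add atoms: none
Why: Proposed new method: a catalytic amount of methoxide turns 6 into its malonate anion, which adds to the ynone carbon carrying CH2OTIPS (bond C1'–C2') to give enone 12, and the excess NaOMe then equilibrates the enone geometry and forms the methyl ketone enolate, which attacks one malonate ester (bond C5'–C6') to give the enolate of dione 13; methoxide finally attacks the ester left on the quaternary C1', which departs as dimethyl carbonate while ring B aromatises to the resorcinol dianion. The closest known reaction type is the Michael–Dieckmann synthesis of resorcinols from malonates and alkynones; an oxygen-bearing malonate and the loss of the blocking ester in the same flask (a retro-Claisen-type dealkoxycarbonylation, here driven by aromatisation) are the untested parts. Ring B closes by a 6-exo-trig Dieckmann condensation. No stereocentre is formed in 14, and the quaternary centre of 13 is destroyed. The step needs the intermolecular Michael addition to outrun a five-membered Dieckmann closure of the malonate anion onto the ring A ester, which is secured by the low temperature, catalytic base and excess ynone of the first stage, by the di-ortho-substituted and therefore shielded ring A ester, and by the absence of a malonate C–H in 12. The polarised ynone fixes the regiochemistry of the addition, and methyl esters in NaOMe/MeOH make any ester exchange invisible.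

Step 7
Reactants: 14 methyl 2-[2,4-dihydroxy-6-(triisopropylsilyloxymethyl)phenoxy]-4-methyl-6-(2-methylbut-3-en-2-yloxy)benzoate
Product: 15 methyl 2-[2,4-dimethoxy-6-(triisopropylsilyloxymethyl)phenoxy]-4-methyl-6-(2-methylbut-3-en-2-yloxy)benzoate
Conditions: MeI (excess), K2CO3, acetone, rt
Reagents that add atoms: iodomethane, CI
Why: Williamson methylation of both ring B phenoxides; ring A has no free phenol at this stage, so no selectivity problem arises.

Step 8
Reactants: 15 methyl 2-[2,4-dimethoxy-6-(triisopropylsilyloxymethyl)phenoxy]-4-methyl-6-(2-methylbut-3-en-2-yloxy)benzoate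
Product: 17 methyl 2-[2,4-dimethoxy-6-(triisopropylsilyloxymethyl)phenoxy]-6-hydroxy-4-methyl-5-(3-methylbut-2-enyl)benzoate, via cyclohexadienone 16 (not isolated)
Conditions: PhMe, 120 °C, sealed tube
Reagents that add atoms: none
Why: Aromatic Claisen rearrangement ([3,3]-sigmatropic shift) of the 1,1-dimethylallyl aryl ether should deliver the allyl unit with inversion to C5, the only unsubstituted ortho carbon, and dienone 16 tautomerises to the hydrogen-bonded phenol.

Step 9
Reactants: 17 methyl 2-[2,4-dimethoxy-6-(triisopropylsilyloxymethyl)phenoxy]-6-hydroxy-4-methyl-5-(3-methylbut-2-enyl)benzoate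
Product: 18 methyl 6-hydroxy-2-[2-(hydroxymethyl)-4,6-dimethoxyphenoxy]-4-methyl-5-(3-methylbut-2-enyl)benzoate
Conditions: TBAF, AcOH, THF, 0 °C to rt
Reagents that add atoms: none
Why: Fluoride cleavage of the silyl ether, buffered with acetic acid so that the liberated alkoxide cannot close onto the ring A ester.

**Compound list**

1 | methyl 2,6-dihydroxy-4-methylbenzoate | COC(=O)c1c(O)cc(C)cc1O | starting material
2 | 3-chloro-3-methylbut-1-yne | CC(C)(Cl)C#C | starting material
3 | methyl 2-hydroxy-4-methyl-6-(2-methylbut-3-yn-2-yloxy)benzoate | COC(=O)c1c(O)cc(C)cc1OC(C)(C)C#C | intermediate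
4 | methyl 2-hydroxy-4-methyl-6-(2-methylbut-3-en-2-yloxy)benzoate | COC(=O)c1c(O)cc(C)cc1OC(C)(C)C=C | intermediate
5 | dimethyl bromomalonate | COC(=O)C(Br)C(=O)OC | starting material
6 | dimethyl 2-[2-(methoxycarbonyl)-5-methyl-3-(2-methylbut-3-en-2-yloxy)phenoxy]malonate | COC(=O)C(Oc1cc(C)cc(OC(C)(C)C=C)c1C(=O)OC)C(=O)OC | intermediate
7 | prop-2-yn-1-ol | C#CCO | starting material
8 | triisopropyl(prop-2-yn-1-yloxy)silane | C#CCO[Si](C(C)C)(C(C)C)C(C)C | intermediate
9 | lithium 3-(triisopropylsilyloxy)prop-1-yn-1-ide (lithium acetylide of 8) | [Li]C#CCO[Si](C(C)C)(C(C)C)C(C)C | intermediate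
10 | lithium 2-[methoxy(methyl)amino]-5-(triisopropylsilyloxy)pent-3-yn-2-olate (racemic) | CC([O-])(N(C)OC)C#CCO[Si](C(C)C)(C(C)C)C(C)C.[Li+] | intermediate
11 | 5-(triisopropylsilyloxy)pent-3-yn-2-one | CC(=O)C#CCO[Si](C(C)C)(C(C)C)C(C)C | intermediate
12 | dimethyl 2-[2-(methoxycarbonyl)-5-methyl-3-(2-methylbut-3-en-2-yloxy)phenoxy]-2-[4-oxo-1-(triisopropylsilyloxy)pent-2-en-2-yl]malonate (E/Z mixture) | COC(=O)C(Oc1cc(C)cc(OC(C)(C)C=C)c1C(=O)OC)(C(=O)OC)C(CO[Si](C(C)C)(C(C)C)C(C)C)=CC(C)=O | intermediate
13 | methyl 1-[2-(methoxycarbonyl)-5-methyl-3-(2-methylbut-3-en-2-yloxy)phenoxy]-4,6-dioxo-2-(triisopropylsilyloxymethyl)cyclohex-2-ene-1-carboxylate (racemic, present as its sodium enolate) | COC(=O)C1(Oc2cc(C)cc(OC(C)(C)C=C)c2C(=O)OC)C(CO[Si](C(C)C)(C(C)C)C(C)C)=CC(=O)CC1=O | intermediate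
14 | methyl 2-[2,4-dihydroxy-6-(triisopropylsilyloxymethyl)phenoxy]-4-methyl-6-(2-methylbut-3-en-2-yloxy)benzoate | COC(=O)c1c(Oc2c(CO[Si](C(C)C)(C(C)C)C(C)C)cc(O)cc2O)cc(C)cc1OC(C)(C)C=C | intermediate
15 | methyl 2-[2,4-dimethoxy-6-(triisopropylsilyloxymethyl)phenoxy]-4-methyl-6-(2-methylbut-3-en-2-yloxy)benzoate | COC(=O)c1c(Oc2c(CO[Si](C(C)C)(C(C)C)C(C)C)cc(OC)cc2OC)cc(C)cc1OC(C)(C)C=C | intermediate
16 | methyl 2-[2,4-dimethoxy-6-(triisopropylsilyloxymethyl)phenoxy]-4-methyl-5-(3-methylbut-2-enyl)-6-oxocyclohexa-1,3-diene-1-carboxylate (racemic) | COC(=O)C1=C(Oc2c(CO[Si](C(C)C)(C(C)C)C(C)C)cc(OC)cc2OC)C=C(C)C(CC=C(C)C)C1=O | intermediate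
17 | methyl 2-[2,4-dimethoxy-6-(triisopropylsilyloxymethyl)phenoxy]-6-hydroxy-4-methyl-5-(3-methylbut-2-enyl)benzoate | COC(=O)c1c(Oc2c(CO[Si](C(C)C)(C(C)C)C(C)C)cc(OC)cc2OC)cc(C)c(CC=C(C)C)c1O | intermediate
18 | methyl 6-hydroxy-2-[2-(hydroxymethyl)-4,6-dimethoxyphenoxy]-4-methyl-5-(3-methylbut-2-enyl)benzoate | COC(=O)c1c(Oc2c(CO)cc(OC)cc2OC)cc(C)c(CC=C(C)C)c1O | target

**Step count**

Total: 9 steps. Longest linear sequence: 7 steps (steps 1, 2, 3, 6, 7, 8, 9, from 1 to 18); steps 4 and 5 form the two-step side branch to 11.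

**Steps most likely to fail**

Step 6. The malonate anion may close onto the ring A ester in a five-membered Dieckmann reaction and then lose an ester group irreversibly before it meets the ynone, or the sequence may stall before the dealkoxycarbonylative aromatisation. The fallback builds the diaryl ether by a known copper-catalysed Ullmann coupling onto a preformed ring B. It sets out from 1, used in excess, which is coupled with 2-bromo-3,5-dimethoxybenzaldehyde (COc1cc(OC)c(Br)c(C=O)c1) using CuI, picolinic acid and K3PO4 in DMSO at 90 °C to give methyl 2-(2-formyl-4,6-dimethoxyphenoxy)-6-hydroxy-4-methylbenzoate F1. The remaining phenol is etherified with 2 under the conditions of step 1 to give methyl 2-(2-formyl-4,6-dimethoxyphenoxy)-4-methyl-6-(2-methylbut-3-yn-2-yloxy)benzoate F2. Lindlar semi-hydrogenation gives methyl 2-(2-formyl-4,6-dimethoxyphenoxy)-4-methyl-6-(2-methylbut-3-en-2-yloxy)benzoate F3, and heating as in step 8 gives methyl 2-(2-formyl-4,6-dimethoxyphenoxy)-6-hydroxy-4-methyl-5-(3-methylbut-2-enyl)benzoate F4. NaBH4 in MeOH at 0 °C then reduces the aldehyde in the presence of the ester, and the path rejoins the route at 18.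

Step 3. Bromine transfer from the bromomalonate to the phenoxide, or base-induced condensation of the product malonate onto the neighbouring ester, may take the place of O-alkylation. The fallback replaces the SN2 reaction by a carbenoid O–H insertion, which needs neither base nor an electrophilic halogen. It sets out from 4, which is treated with dimethyl diazomalonate (COC(=O)C(=[N+]=[N-])C(=O)OC) and Rh2(OAc)4 in CH2Cl2 at 40 °C, and it returns directly to 6 without any new compound.

Step 8. The tertiary allyl ether may ionise and lose its five-carbon unit on heating, or the allyl group may travel by way of the ester-bearing ortho carbon to C3. The fallback exchanges the tertiary ether for a simple allyl ether, whose Claisen shift cannot ionise, and then trims the olefin. It sets out from 15, whose 1,1-dimethylallyl group is removed with Pd(PPh3)4 and morpholine in THF to give methyl 2-[2,4-dimethoxy-6-(triisopropylsilyloxymethyl)phenoxy]-6-hydroxy-4-methylbenzoate F5. Allyl bromide and K2CO3 in DMF give methyl 6-(allyloxy)-2-[2,4-dimethoxy-6-(triisopropylsilyloxymethyl)phenoxy]-4-methylbenzoate F6. Claisen rearrangement in N,N-diethylaniline at 190 °C gives methyl 5-allyl-2-[2,4-dimethoxy-6-(triisopropylsilyloxymethyl)phenoxy]-6-hydroxy-4-methylbenzoate F7. Cross-metathesis with 2-methylbut-2-ene and second-generation Grubbs catalyst in CH2Cl2 at 40 °C converts the allyl into the prenyl group, and the path comes back to the route at 17.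

**Further compounds**

F1 | step 6 | methyl 2-(2-formyl-4,6-dimethoxyphenoxy)-6-hydroxy-4-methylbenzoate | COC(=O)c1c(O)cc(C)cc1Oc1c(C=O)cc(OC)cc1OC
F2 | step 6 | methyl 2-(2-formyl-4,6-dimethoxyphenoxy)-4-methyl-6-(2-methylbut-3-yn-2-yloxy)benzoate | COC(=O)c1c(OC(C)(C)C#C)cc(C)cc1Oc1c(C=O)cc(OC)cc1OC
F3 | step 6 | methyl 2-(2-formyl-4,6-dimethoxyphenoxy)-4-methyl-6-(2-methylbut-3-en-2-yloxy)benzoate | COC(=O)c1c(OC(C)(C)C=C)cc(C)cc1Oc1c(C=O)cc(OC)cc1OC
F4 | step 6 | methyl 2-(2-formyl-4,6-dimethoxyphenoxy)-6-hydroxy-4-methyl-5-(3-methylbut-2-enyl)benzoate | COC(=O)c1c(Oc2c(C=O)cc(OC)cc2OC)cc(C)c(CC=C(C)C)c1O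
F0 | step 3 | none | none
F5 | step 8 | methyl 2-[2,4-dimethoxy-6-(triisopropylsilyloxymethyl)phenoxy]-6-hydroxy-4-methylbenzoate | COC(=O)c1c(O)cc(C)cc1Oc1c(CO[Si](C(C)C)(C(C)C)C(C)C)cc(OC)cc1OC
F6 | step 8 | methyl 6-(allyloxy)-2-[2,4-dimethoxy-6-(triisopropylsilyloxymethyl)phenoxy]-4-methylbenzoate | COC(=O)c1c(OCC=C)cc(C)cc1Oc1c(CO[Si](C(C)C)(C(C)C)C(C)C)cc(OC)cc1OC
F7 | step 8 | methyl 5-allyl-2-[2,4-dimethoxy-6-(triisopropylsilyloxymethyl)phenoxy]-6-hydroxy-4-methylbenzoate | COC(=O)c1c(O)c(CC=C)c(C)cc1Oc1c(CO[Si](C(C)C)(C(C)C)C(C)C)cc(OC)cc1OC
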